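The flavan is disconnected at O1–C8a and at the C8–CH2 bond. In benzo ring A the pyran oxygen (on C8a) and the ethylene bridge (on C8) sit on adjacent carbons. The C7 methoxy flanks C8 and the chain-bearing C4a flanks C8a, which is the substitution pattern of a trapped C8–C8a aryne. In one operation the tethered C2 alkoxide adds to C8a, closing the dihydropyran ring, and the C8 aryllithium left behind is formylated by DMF. The precursor is an open-chain (S)-1-phenyl-3-arylpropan-1-ol whose aryl ring bears fluorine ortho to the chain and two methoxy groups. Wittig union with a phenolic benzylphosphonium salt and alkene saturation complete the target.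

Key step: step 5

Remark: ring atoms are given in flavan numbering (O1, C2–C4, C4a, C5–C8, C8a). Compound 19 is drawn as the E alkene, but either geometry is acceptable because step 11 removes it. Compounds 1, 4 and 12 are taken to be commercial.

Step 1
Reactants: 1 1-fluoro-3,5-dimethoxybenzene
Product: 3 2-fluoro-4,6-dimethoxybenzaldehyde, via aryl iminium salt 2 (not isolated)
Conditions: POCl3 (1.5 equiv), DMF, 0 °C → 60 °C; ice-water, rt; chromatography or crystallisation
Reagents that add atoms: N,N-dimethylformamide, CN(C)C=O (formyl carbon); water, O (carbonyl oxygen, on hydrolysis of 2)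
Why: Vilsmeier–Haack formylation, in which the chloroiminium ion attacks the position para to one methoxy group and ortho to the other (next to the small fluorine) rather than the more crowded site between the two methoxy groups, and the minor 4-fluoro-2,6-dimethoxy isomer is removed on purification.

Step 2
Reactants: 3 2-fluoro-4,6-dimethoxybenzaldehyde; 4 acetophenone
Product: 5 (E)-3-(2-fluoro-4,6-dimethoxyphenyl)-1-phenylprop-2-en-1-one
Conditions: KOH (1.2 equiv), EtOH, 0 °C → rt
Reagents that add atoms: none
Why: Claisen–Schmidt aldol condensation of a non-enolisable aldehyde with a methyl ketone gives the E enone under thermodynamic control, and the two methoxy donors keep the ring too electron-rich for fluoride displacement by hydroxide or ethoxide at this temperature.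

Step 3
Reactants: 5 (E)-3-(2-fluoro-4,6-dimethoxyphenyl)-1-phenylprop-2-en-1-one
Product: 6 3-(2-fluoro-4,6-dimethoxyphenyl)-1-phenylpropan-1-one
Conditions: H2 (1 atm), 10% Pd/C, Ph2S (0.01 equiv), EtOAc, rt
Reagents that add atoms: none
Why: Heterogeneous hydrogenation over sulfide-poisoned palladium saturates only the enone C=C, leaving untouched the C–F bond and the aryl ketone, whose uncontrolled reduction would give racemic alcohol.

Step 4
Reactants: 6 3-(2-fluoro-4,6-dimethoxyphenyl)-1-phenylpropan-1-one
Product: 7 (S)-3-(2-fluoro-4,6-dimethoxyphenyl)-1-phenylpropan-1-ol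
Conditions: (R)-Me-CBS [(R)-1-methyl-3,3-diphenyltetrahydro-1H,3H-pyrrolo[1,2-c][1,3,2]oxazaborole] (10 mol %), BH3·SMe2 (1.0 equiv), THF, −20 °C, slow addition of 6; MeOH
Reagents that add atoms: none
Why: CBS reduction, in which the borane-loaded oxazaborolidine binds the ketone with phenyl as the large and the CH2CH2Ar chain as the small group, so the R catalyst (the enantiomer that converts acetophenone into (S)-1-phenylethanol) delivers hydride to the Re face and sets the S carbinol, whose ee and absolute sense are checked here by chiral HPLC and Mosher ester analysis.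

Step 5
Reactants: 7 (S)-3-(2-fluoro-4,6-dimethoxyphenyl)-1-phenylpropan-1-ol
Product: 11 (S)-5,7-dimethoxy-2-phenylchromane-8-carbaldehyde, via lithiated fluoroarene alkoxide 8 (not isolated), via aryne alkoxide 9 (not isolated), via 8-lithioflavan 10 (not isolated)
Conditions: n-BuLi (1.0 equiv), THF (0.03 M), −78 °C; LiTMP (lithium 2,2,6,6-tetramethylpiperidide, 2.5 equiv, from the amine and n-BuLi), −78 °C, 1 h; → −20 °C (followed on D2O-quenched aliquots); recool to −78 °C, DMF (8 equiv), → 0 °C; aq NH4Cl
Reagents that add atoms: N,N-dimethylformamide, CN(C)C=O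
Why: n-BuLi takes the hydroxyl proton and the acidity-driven amide base removes the ring proton flanked by F and OMe to give 8, warming expels LiF to open the C8–C8a aryne 9, the tethered alkoxide adds to C8a, and the aryllithium 10 left at C8, held between O1 and the C7 methoxy, is formylated by DMF. The closest known reaction type is the base-induced aryne cyclisation of halophenyl-alkyl amines, amides and alcohols in which the ortho-metalated heterocycle so formed is quenched with an electrophile. The dihydropyran ring closes in a 6-exo-dig sense, O1 attacking C8a while the in-plane π bond to C8 lies outside the new ring. No stereocentre is created, and C2 keeps the S configuration because only the aryl C–O bond is made and the carbinol C–O bond is never broken. Site selectivity of metalation is secured because only the anion next to fluorine can lose LiF, any anion between the two methoxy groups being returned through the amine, and the sense of addition is secured by the three-carbon tether and by the inductive pull of the C7 methoxy, both of which put oxygen on C8a and charge on C8. The hindered base, high dilution, no more than one equivalent of free amine and a ceiling of about −20 °C are meant to suppress amine or aryllithium addition to the aryne and C8-to-C6 proton shuffling before the quench.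

Step 6
Reactants: 12 2,6-dimethoxytoluene
Product: 14 3,5-dimethoxy-4-methylphenol, via arylboronate 13 (not isolated)
Conditions: [Ir(OMe)(cod)]2 (1.5 mol %), 4,4'-di-tert-butyl-2,2'-bipyridine (3 mol %), B2pin2 (0.7 equiv), THF, 80 °C; then 0 °C, aq NaOH, 30% H2O2; 1 M HCl
Reagents that add atoms: hydrogen peroxide, OO (phenol oxygen); bis(pinacolato)diboron, CC1(C)OB(OC1(C)C)B1OC(C)(C)C(C)(C)O1 (boryl group of 13 only, lost again in the oxidation)
Why: Sterically governed iridium-catalysed aromatic C–H borylation can reach only C4–H, the one ring hydrogen without an ortho substituent, and the boronate is oxidised in the same flask by a 1,2-aryl shift from boron to oxygen that keeps the ring position.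

Step 7
Reactants: 14 3,5-dimethoxy-4-methylphenol
Product: 15 6-hydroxy-2,4-dimethoxy-3-methylbenzaldehyde
Conditions: MgCl2 (anhydrous, 1.5 equiv), Et3N (3.75 equiv), (CH2O)n (6 equiv), MeCN, reflux; 1 M HCl
Reagents that add atoms: paraformaldehyde (as formaldehyde), C=O
Why: Casnati–Skattebøl ortho-formylation, in which the magnesium phenoxide delivers formaldehyde to the ortho carbon and a second formaldehyde oxidises the benzylic alkoxide by hydride transfer; the para position is blocked by methyl and the two ortho positions are equivalent, so only one isomer can form.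

Step 8
Reactants: 15 6-hydroxy-2,4-dimethoxy-3-methylbenzaldehyde
Product: 16 2-(hydroxymethyl)-3,5-dimethoxy-4-methylphenol
Conditions: NaBH4 (1.0 equiv), THF–EtOH, 0 °C, 20 min; aq NaH2PO4/Na2HPO4 buffer (pH 7); concentrated cold and used at once
Reagents that add atoms: none
Why: Borohydride reduction of the aldehyde is fast at 0 °C, and limiting the hydride, the time and the acidity of the quench guards against quinone methide formation and over-reduction of the benzylic position.

Step 9
Reactants: 16 2-(hydroxymethyl)-3,5-dimethoxy-4-methylphenol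
Product: 17 (6-hydroxy-2,4-dimethoxy-3-methylbenzyl)triphenylphosphonium bromide
Conditions: PPh3·HBr (1.2 equiv), MeCN, slow addition of 16 at rt, then 60 °C; Et2O (precipitation)
Reagents that add atoms: triphenylphosphine hydrobromide, [Br-].c1ccc(cc1)[PH+](c1ccccc1)c1ccccc1
Why: Acid-promoted SN1-type substitution of an electron-rich benzylic alcohol by triphenylphosphine, the standard preparation of 2-hydroxybenzylphosphonium salts, with inverse addition so that the benzylic cation always meets excess phosphine rather than a second arene.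

Step 10
Reactants: 17 (6-hydroxy-2,4-dimethoxy-3-methylbenzyl)triphenylphosphonium bromide; 11 (S)-5,7-dimethoxy-2-phenylchromane-8-carbaldehyde
Product: 19 2-{(E)-2-[(S)-5,7-dimethoxy-2-phenylchroman-8-yl]ethenyl}-3,5-dimethoxy-4-methylphenol, via oxido ylide 18 (not isolated)
Conditions: 17 (1.3 equiv), KOt-Bu (2.7 equiv), THF, 0 °C, 30 min; 11 (1.0 equiv), 0 → 50 °C; aq NH4Cl
Reagents that add atoms: none
Why: Wittig olefination with a semi-stabilised benzylic ylide, in which the first equivalent of base is taken by the phenol and the second forms 18, whose oxido group raises its nucleophilicity towards the hindered, non-enolisable aldehyde, while C2 is untouched and the alkene geometry is of no consequence.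

Step 11
Reactants: 19 2-{(E)-2-[(S)-5,7-dimethoxy-2-phenylchroman-8-yl]ethenyl}-3,5-dimethoxy-4-methylphenol
Product: 20 2-{2-[(S)-5,7-dimethoxy-2-phenylchroman-8-yl]ethyl}-3,5-dimethoxy-4-methylphenol (CNP0000262.1)
Conditions: H2 (1 atm), 10% Pd/C, Ph2S (0.01 equiv), EtOAc–MeOH, rt
Reagents that add atoms: none
Why: Catalytic hydrogenation over the same sulfide-poisoned palladium, which reduces alkenes but does not hydrogenolyse benzylic ethers, saturates the stilbene while the benzylic C2–O1 bond and the stereocentre stay intact.

Compound list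
1 | 1-fluoro-3,5-dimethoxybenzene | COc1cc(F)cc(OC)c1 | starting material
2 | (2-fluoro-4,6-dimethoxybenzylidene)dimethyliminium dichlorophosphate (aryl iminium salt, not isolated) | C[N+](C)=Cc1c(F)cc(OC)cc1OC.[O-]P(=O)(Cl)Cl | intermediate
3 | 2-fluoro-4,6-dimethoxybenzaldehyde | COc1cc(F)c(C=O)c(OC)c1 | intermediate
4 | acetophenone | CC(=O)c1ccccc1 | starting material
5 | (E)-3-(2-fluoro-4,6-dimethoxyphenyl)-1-phenylprop-2-en-1-one | O=C(/C=C/c1c(F)cc(OC)cc1OC)c1ccccc1 | intermediate
6 | 3-(2-fluoro-4,6-dimethoxyphenyl)-1-phenylpropan-1-one | O=C(CCc1c(F)cc(OC)cc1OC)c1ccccc1 | intermediate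
7 | (S)-3-(2-fluoro-4,6-dimethoxyphenyl)-1-phenylpropan-1-ol | O[C@H](c1ccccc1)CCc1c(F)cc(OC)cc1OC | intermediate
8 | lithium (S)-3-(2-fluoro-3-lithio-4,6-dimethoxyphenyl)-1-phenylpropan-1-olate (lithiated fluoroarene alkoxide, not isolated) | [Li]O[C@H](c1ccccc1)CCc1c(F)c([Li])c(OC)cc1OC | intermediate
9 | lithium (S)-3-(2,3-didehydro-4,6-dimethoxyphenyl)-1-phenylpropan-1-olate (aryne alkoxide, not isolated) | [Li]O[C@H](c1ccccc1)CCC1=C(OC)C=C(OC)C#C1 | intermediate
10 | (S)-8-lithio-5,7-dimethoxy-2-phenylchromane (8-lithioflavan, not isolated) | [Li]c1c(OC)cc(OC)c2c1O[C@H](c1ccccc1)CC2 | intermediate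
11 | (S)-5,7-dimethoxy-2-phenylchromane-8-carbaldehyde | O=Cc1c(OC)cc(OC)c2c1O[C@H](c1ccccc1)CC2 | intermediate
12 | 2,6-dimethoxytoluene | COc1cccc(OC)c1C | starting material
13 | 2-(3,5-dimethoxy-4-methylphenyl)-4,4,5,5-tetramethyl-1,3,2-dioxaborolane (arylboronate, not isolated) | COc1cc(B2OC(C)(C)C(C)(C)O2)cc(OC)c1C | intermediate
14 | 3,5-dimethoxy-4-methylphenol | COc1cc(O)cc(OC)c1C | intermediate
15 | 6-hydroxy-2,4-dimethoxy-3-methylbenzaldehyde | COc1cc(O)c(C=O)c(OC)c1C | intermediate
16 | 2-(hydroxymethyl)-3,5-dimethoxy-4-methylphenol | COc1cc(O)c(CO)c(OC)c1C | intermediate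
17 | (6-hydroxy-2,4-dimethoxy-3-methylbenzyl)triphenylphosphonium bromide | COc1cc(O)c(C[P+](c2ccccc2)(c2ccccc2)c2ccccc2)c(OC)c1C.[Br-] | intermediate
18 | potassium 3,5-dimethoxy-4-methyl-2-[(triphenyl-λ5-phosphanylidene)methyl]phenolate (oxido ylide, not isolated) | COc1cc([O-])c(C=P(c2ccccc2)(c2ccccc2)c2ccccc2)c(OC)c1C.[K+] | intermediate
19 | 2-{(E)-2-[(S)-5,7-dimethoxy-2-phenylchroman-8-yl]ethenyl}-3,5-dimethoxy-4-methylphenol | COc1cc(O)c(/C=C/c2c(OC)cc(OC)c3c2O[C@H](c2ccccc2)CC3)c(OC)c1C | intermediate
20 | 2-{2-[(S)-5,7-dimethoxy-2-phenylchroman-8-yl]ethyl}-3,5-dimethoxy-4-methylphenol (CNP0000262.1) | COc1cc(O)c(CCc2c(OC)cc(OC)c3c2O[C@H](c2ccccc2)CC3)c(OC)c1C | target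

Total step count: 11. Longest linear sequence: 7 steps (1, 2, 3, 4, 5, 10, 11). The phenol branch (6, 7, 8, 9) joins at step 10.

Steps most likely to fail

**Step 5 (key step).**
- Risk: the aryne may be intercepted by the amide base or by a second aryllithium before the tethered alkoxide closes the ring. The liberated amine may also shuttle a proton onto C8, so that the metal is lost or drifts to C6 before DMF arrives.
- Fallback (sets out from 4, returns at 11): the ring is closed at the other C–O bond and C8 is functionalised afterwards. Commercial 2-hydroxy-4,6-dimethoxybenzaldehyde F1 is condensed with 4 (KOH, EtOH) to (E)-3-(2-hydroxy-4,6-dimethoxyphenyl)-1-phenylprop-2-en-1-one F2. One-pot C=C and C=O asymmetric transfer hydrogenation with RuCl[(R,R)-TsDPEN](p-cymene) and HCO2Na in H2O–MeOH should give (R)-2-(3-hydroxy-3-phenylpropyl)-3,5-dimethoxyphenol F3. Mitsunobu etherification (PPh3, DIAD, THF, 0 °C) closes O1–C2 with inversion to (S)-5,7-dimethoxy-2-phenylchromane F4. NBS (CH2Cl2, −40 °C) is expected to brominate C8, as it does in 5,7-di-O-alkylated flavan-3-ols, giving (S)-8-bromo-5,7-dimethoxy-2-phenylchromane F5, with the site to be confirmed by NOE. Bromine–lithium exchange (n-BuLi, THF, −78 °C) then produces 10 with no amine present, and DMF converts it into 11.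

**Step 10.**
- Risk: carbonyl addition between two doubly ortho-substituted partners may be sluggish. Expulsion of triphenylphosphine from the phenoxide–phosphonium betaine and quinone-methide oligomerisation could then take over.
- Fallback (sets out from 11 and 14, returns at 20): the olefination is replaced by an alkyne cross-coupling, whose linear link tolerates four ortho substituents. Seyferth–Gilbert homologation of 11 with dimethyl (1-diazo-2-oxopropyl)phosphonate (K2CO3, MeOH) gives (S)-8-ethynyl-5,7-dimethoxy-2-phenylchromane F6. Phenol 14 is iodinated (NIS, MeCN, 0 °C) to 2-iodo-3,5-dimethoxy-4-methylphenol F7 and benzylated (BnBr, K2CO3, acetone) to 1-(benzyloxy)-2-iodo-3,5-dimethoxy-4-methylbenzene F8; the ether prevents benzofuran formation. Sonogashira coupling (PdCl2(PPh3)2, CuI, Et3N–DMF, 60 °C) gives (S)-8-{[6-(benzyloxy)-2,4-dimethoxy-3-methylphenyl]ethynyl}-5,7-dimethoxy-2-phenylchromane F9. Hydrogenation over unpoisoned Pd/C (H2, 1 atm, EtOAc–EtOH) saturates the alkyne and cleaves the primary benzyl ether, which should go much faster than the ring C2–O1 bond, to give 20.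

**Step 9.**
- Risk: ionisation of the very electron-rich salicyl alcohol and Friedel–Crafts self-condensation may outrun capture by the phosphine.
- Fallback (sets out from 14, returns at 19 through ylide 18): the benzylic carbon is introduced at the amine level, so neither 15 nor 16 is needed and no acid is used. Mannich aminomethylation of 14 (aq Me2NH, aq CH2O, EtOH, rt) gives 2-[(dimethylamino)methyl]-3,5-dimethoxy-4-methylphenol F10. MeI (Et2O, 0 °C → rt) gives (6-hydroxy-2,4-dimethoxy-3-methylbenzyl)trimethylammonium iodide F11. Heating with PPh3 in MeCN exchanges trimethylamine for the phosphine to give (6-hydroxy-2,4-dimethoxy-3-methylbenzyl)triphenylphosphonium iodide F12. With KOt-Bu this forms the same ylide 18, which reacts with 11 to give 19.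

Further compounds
F1 | step 5 | 2-hydroxy-4,6-dimethoxybenzaldehyde (bought) | COc1cc(O)c(C=O)c(OC)c1
F2 | step 5 | (E)-3-(2-hydroxy-4,6-dimethoxyphenyl)-1-phenylprop-2-en-1-one | O=C(/C=C/c1c(O)cc(OC)cc1OC)c1ccccc1
F3 | step 5 | (R)-2-(3-hydroxy-3-phenylpropyl)-3,5-dimethoxyphenol | O[C@@H](c1ccccc1)CCc1c(O)cc(OC)cc1OC
F4 | step 5 | (S)-5,7-dimethoxy-2-phenylchromane | COc1cc(OC)c2c(c1)O[C@H](c1ccccc1)CC2
F5 | step 5 | (S)-8-bromo-5,7-dimethoxy-2-phenylchromane | COc1cc(OC)c2c(c1Br)O[C@H](c1ccccc1)CC2
F6 | step 10 | (S)-8-ethynyl-5,7-dimethoxy-2-phenylchromane | C#Cc1c(OC)cc(OC)c2c1O[C@H](c1ccccc1)CC2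
F7 | step 10 | 2-iodo-3,5-dimethoxy-4-methylphenol | COc1cc(O)c(I)c(OC)c1C
F8 | step 10 | 1-(benzyloxy)-2-iodo-3,5-dimethoxy-4-methylbenzene | COc1cc(OCc2ccccc2)c(I)c(OC)c1C
F9 | step 10 | (S)-8-{[6-(benzyloxy)-2,4-dimethoxy-3-methylphenyl]ethynyl}-5,7-dimethoxy-2-phenylchromane | COc1cc(OCc2ccccc2)c(C#Cc2c(OC)cc(OC)c3c2O[C@H](c2ccccc2)CC3)c(OC)c1C
F10 | step 9 | 2-[(dimethylamino)methyl]-3,5-dimethoxy-4-methylphenol | COc1cc(O)c(CN(C)C)c(OC)c1C
F11 | step 9 | (6-hydroxy-2,4-dimethoxy-3-methylbenzyl)trimethylammonium iodide | COc1cc(O)c(C[N+](C)(C)C)c(OC)c1C.[I-]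
F12 | step 9 | (6-hydroxy-2,4-dimethoxy-3-methylbenzyl)triphenylphosphonium iodide | COc1cc(O)c(C[P+](c2ccccc2)(c2ccccc2)c2ccccc2)c(OC)c1C.[I-]
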